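## Retrosynthetic overview

1. The aryl allyl ether is cut first. Mitsunobu O-alkylation joins 4-hydroxy-5-methylcoumarin to the primary allylic alcohol of the sesquiterpene diol. The pyranone ring of the coumarin is made separately from an o-hydroxyacetophenone.
2. The diol comes from one hydride reduction of a 2,2-dimethyl-6-methylidene-3-oxocyclohexyl enoate. The side chain at C-1 directs the hydride, so the C-3 carbinol forms cis to it.
3. The cyclohexanone, with its C=CH2 already in place, is an isomer of a 1-vinyl-2-methylidenecyclobutanol. The four-membered ring takes up the two vinyl carbons through Rh-alkoxide β-carbon elimination followed by 6-endo conjugate addition.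
4. The enabling feature is the strained cyclobutane ring. Its carbinol carbon C-3 carries the vinyl group and lies between the quaternary C-2 (CMe2) and the sp2 carbon C-4 (=CH2). Only the C3–C4 bond can therefore open, and it gives an alkenyl-rhodium next to a newly formed vinyl ketone.
5. The cyclobutane, its CMe2 group and the side-chain stereocentre come from (+)-α-pinene, and the E-enoate arm is attached by Negishi coupling. Ring order: cyclobutane (chiral pool), then cyclohexane (key step), with the coumarin pyranone made in parallel.

Key step: step 10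

Assumption: (+)-α-pinene of high enantiomeric purity is the only source of chirality. The vinyl carbinol is used as its mixture of carbinol epimers, because that carbon becomes the ketone carbon in the key step.

## Route

Step 1
Reactants: 1 (+)-α-pinene, (1R,5R)
Product: 2 cis-pinonic acid, 2-[(1S,3S)-3-acetyl-2,2-dimethylcyclobutyl]acetic acid
Conditions: RuCl3·xH2O (cat.), NaIO4, MeCN/EtOAc/H2O, rt
Reagents that add atoms: sodium periodate, [Na+].[O-]I(=O)(=O)=O
Why: RuO4-catalysed oxidative cleavage of the trisubstituted alkene opens only the six-membered ring, so the cyclobutane, its CMe2 group and both ring stereocentres (cis by origin) pass unchanged into 2.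

Step 2
Reactants: 2 cis-pinonic acid
Product: 3 2-[(1S,3S)-3-acetoxy-2,2-dimethylcyclobutyl]acetic acid
Conditions: mCPBA, TFA (cat.), CH2Cl2, rt, dark
Reagents that add atoms: mCPBA, OOC(=O)c1cccc(Cl)c1
Why: In this Baeyer–Villiger oxidation the secondary cyclobutyl carbon migrates in preference to methyl and with retention, and no alkene is present yet to compete for the peracid.

Step 3
Reactants: 3 acetoxy acid
Product: 4 (1S,3R)-3-(2-hydroxyethyl)-2,2-dimethylcyclobutan-1-ol (cis)
Conditions: LiAlH4, THF, 0 °C to reflux; aqueous work-up
Reagents that add atoms: none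
Why: LiAlH4 reduces the acid to the primary alcohol and cleaves the acetate in the same operation without touching either ring stereocentre.

Step 4
Reactants: 4 diol
Product: 5 (1S,3S)-3-(2-iodoethyl)-2,2-dimethylcyclobutan-1-ol
Conditions: I2, PPh3, imidazole, CH2Cl2, 0 °C
Reagents that add atoms: iodine, II
Why: Appel-type (Garegg–Samuelsson) iodination is SN2 at the alkoxyphosphonium stage, so the unhindered primary alcohol reacts while the neopentyl-type secondary cyclobutanol stays free.

Step 5
Reactants: 5 iodo alcohol
Product: 6 (3S)-3-(2-iodoethyl)-2,2-dimethylcyclobutan-1-one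
Conditions: Dess–Martin periodinane, CH2Cl2, rt
Reagents that add atoms: none
Why: Dess–Martin oxidation is neutral and tolerates the primary iodide, and the remaining stereocentre is β to the new ketone and therefore cannot epimerise.

Step 6
Reactants: 7 ethyl acetoacetate
Product: 8 ethyl (E)-3-[(trifluoromethyl)sulfonyloxy]but-2-enoate
Conditions: Tf2O, aq. Me4NOH, toluene, 5 °C to rt
Reagents that add atoms: triflic anhydride, O=S(=O)(OS(=O)(=O)C(F)(F)F)C(F)(F)F
Why: With a non-chelating ammonium counter-ion, stereoselective enol triflation goes through the open enolate and places OTf trans to the ester, which is the geometry the side chain needs.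

Step 7
Reactants: 6 iodo ketone; 8 (E)-enol triflate
Product: 10 ethyl (E)-5-[(1R)-2,2-dimethyl-3-oxocyclobutyl]-3-methylpent-2-enoate, via alkylzinc iodide 9 (not isolated)
Conditions: Zn dust, LiCl, THF, 40 °C; then 8, Pd(dppf)Cl2 (cat.), THF, rt to 45 °C
Reagents that add atoms: none
Why: LiCl-assisted zinc insertion gives a primary alkylzinc iodide that tolerates the ketone, and the sp3–sp2 Negishi coupling replaces OTf with retention, fixing the E-trisubstituted alkene.

Step 8
Reactants: 10 cyclobutanone
Product: 11 ethyl (E)-5-[(1S)-2,2-dimethyl-4-methylidene-3-oxocyclobutyl]-3-methylpent-2-enoate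
Conditions: (CH2O)n, i-Pr2NH·TFA, TFA (cat.), THF, reflux; used directly
Reagents that add atoms: formaldehyde (as paraformaldehyde), C=O
Why: This Mannich-type direct α-methylenation (aminomethylation, then loss of the amine) can occur only at C-4, because the other α-carbon is the quaternary CMe2.

Step 9
Reactants: 11 α-methylidene cyclobutanone
Product: 12 ethyl (E)-5-[(1S)-3-ethenyl-3-hydroxy-2,2-dimethyl-4-methylidenecyclobutyl]-3-methylpent-2-enoate (both C-3 epimers)
Conditions: CH2=CHMgBr, anhydrous CeCl3, THF, −78 °C
Reagents that add atoms: vinylmagnesium bromide, C=C[Mg]Br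
Why: Organocerium 1,2-addition is favoured by the oxophilic, weakly basic reagent and by strain relief at the cyclobutanone carbon, which suppresses conjugate addition and attack on the enoate, and the carbinol configuration does not matter.

Step 10
Reactants: 12 1-vinyl-2-methylidenecyclobutanol
Product: 13 ethyl (E)-5-[(1R)-2,2-dimethyl-6-methylidene-3-oxocyclohexyl]-3-methylpent-2-enoate
Conditions: [Rh(OH)(cod)]2 (2.5 mol %), dppf (6 mol %), toluene, 80 °C
Reagents that add atoms: none
Why: Proposed new method: Exchange of the tertiary alcohol with Rh–OH gives a rhodium(I) cyclobutanolate, which releases ring strain by β-carbon elimination of the C3–C4 bond and so forms an acyclic alkenyl-rhodium (Rh on the carbon bearing =CH2) together with a vinyl ketone. Syn-insertion of the enone C=C into the Rh–C bond (conjugate addition) then forms the new ring bond, and the oxa-π-allyl rhodium is protonated by the next molecule of 12, so the step is a catalytic isomerisation that enlarges the four-membered ring by the two vinyl carbons. The closest known reaction types are the Rh(I)-catalysed two-carbon enlargement of 1-allenyl- and 1-alkenylcyclobutanols to six-membered ketones by C(sp3)–C(sp3) cleavage and the Rh(I)-catalysed opening of benzocyclobutenols and cyclobutenols at the C(sp3)–C(sp2) bond, and what is new is combining them on a 2-methylidenecyclobutanol. The only ring closed is the cyclohexanone, by a 6-endo-trig closure assisted by the gem-dimethyl group. No stereocentre is created: the side-chain carbon is a spectator that keeps all four substituents, and both carbinol epimers converge on the same ketone. The step needs site-selective cleavage, which is secured because cleaving C3–C2 would give a tertiary alkyl-rhodium at CMe2 and loss of the vinyl group would release no strain, while the alkenyl-rhodium has no easy β-hydride elimination and no Rh–H forms, so the exocyclic methylene should arrive in place and unisomerised.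

Step 11
Reactants: 13 keto ester
Product: 14 (E)-5-[(1R,3S)-3-hydroxy-2,2-dimethyl-6-methylidenecyclohexyl]-3-methylpent-2-en-1-ol
Conditions: LiAlH4, Et2O, −78 to 0 °C; aqueous work-up
Reagents that add atoms: none
Why: In this LiAlH4 reduction the small hydride attacks the ketone from the face opposite the C-1 side chain (axial attack on the chair with the side chain equatorial, as in 4,4-dimethyl-3-keto terpenoids), giving the equatorial (3S)-alcohol cis to the chain, and the enoate is reduced 1,2 to the E-allylic alcohol in the same flask.

Step 12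
Reactants: 15 1-(2-hydroxy-6-methylphenyl)ethanone
Product: 16 4-hydroxy-5-methylcoumarin
Conditions: NaH, (EtO)2CO, toluene, reflux; then aq. HCl
Reagents that add atoms: diethyl carbonate, CCOC(=O)OCC
Why: Claisen-type C-ethoxycarbonylation of the methyl ketone enolate followed by lactonisation onto the phenoxide is the standard way to build the 4-hydroxycoumarin pyranone ring.

Step 13
Reactants: 14 diol; 16 4-hydroxy-5-methylcoumarin
Product: 17 target, 4-{[(E)-5-[(1R,3S)-3-hydroxy-2,2-dimethyl-6-methylidenecyclohexyl]-3-methylpent-2-en-1-yl]oxy}-5-methylcoumarin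
Conditions: PPh3, DIAD, THF, 0 °C to rt
Reagents that add atoms: none
Why: In the Mitsunobu etherification the acidic vinylogous acid 16 is alkylated at O-4 by the activated primary allylic alcohol, while the secondary alcohol next to CMe2 is too hindered to form or displace an alkoxyphosphonium ion and needs no protection.

## Compound list

1 | (+)-α-pinene, (1R,5R) | CC1=CC[C@@H]2C[C@H]1C2(C)C | starting material
2 | cis-pinonic acid, 2-[(1S,3S)-3-acetyl-2,2-dimethylcyclobutyl]acetic acid | OC(=O)C[C@@H]1C[C@H](C(C)=O)C1(C)C | intermediate
3 | 2-[(1S,3S)-3-acetoxy-2,2-dimethylcyclobutyl]acetic acid | OC(=O)C[C@@H]1C[C@H](OC(C)=O)C1(C)C | intermediate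
4 | (1S,3R)-3-(2-hydroxyethyl)-2,2-dimethylcyclobutan-1-ol | OCC[C@@H]1C[C@H](O)C1(C)C | intermediate
5 | (1S,3S)-3-(2-iodoethyl)-2,2-dimethylcyclobutan-1-ol | ICC[C@@H]1C[C@H](O)C1(C)C | intermediate
6 | (3S)-3-(2-iodoethyl)-2,2-dimethylcyclobutan-1-one | ICC[C@@H]1CC(=O)C1(C)C | intermediate
7 | ethyl acetoacetate | CCOC(=O)CC(C)=O | starting material
8 | ethyl (E)-3-[(trifluoromethyl)sulfonyloxy]but-2-enoate | C/C(OS(=O)(=O)C(F)(F)F)=C\C(=O)OCC | intermediate
9 | {2-[(1S)-2,2-dimethyl-3-oxocyclobutyl]ethyl}zinc iodide | I[Zn]CC[C@@H]1CC(=O)C1(C)C | intermediate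
10 | ethyl (E)-5-[(1R)-2,2-dimethyl-3-oxocyclobutyl]-3-methylpent-2-enoate | CCOC(=O)/C=C(\C)CC[C@@H]1CC(=O)C1(C)C | intermediate
11 | ethyl (E)-5-[(1S)-2,2-dimethyl-4-methylidene-3-oxocyclobutyl]-3-methylpent-2-enoate | CCOC(=O)/C=C(\C)CC[C@@H]1C(=C)C(=O)C1(C)C | intermediate
12 | ethyl (E)-5-[(1S)-3-ethenyl-3-hydroxy-2,2-dimethyl-4-methylidenecyclobutyl]-3-methylpent-2-enoate (C-3 epimers) | CCOC(=O)/C=C(\C)CC[C@@H]1C(=C)C(O)(C=C)C1(C)C | intermediate
13 | ethyl (E)-5-[(1R)-2,2-dimethyl-6-methylidene-3-oxocyclohexyl]-3-methylpent-2-enoate | C=C1CCC(=O)C(C)(C)[C@@H]1CC/C(C)=C/C(=O)OCC | intermediate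
14 | (E)-5-[(1R,3S)-3-hydroxy-2,2-dimethyl-6-methylidenecyclohexyl]-3-methylpent-2-en-1-ol | C=C1CC[C@H](O)C(C)(C)[C@@H]1CC/C(C)=C/CO | intermediate
15 | 1-(2-hydroxy-6-methylphenyl)ethanone | CC(=O)c1c(C)cccc1O | starting material
16 | 4-hydroxy-5-methylcoumarin | Cc1cccc2oc(=O)cc(O)c12 | intermediate
17 | CNP0172901.1 | C=C1CC[C@H](O)C(C)(C)[C@@H]1CC/C(C)=C/COc1cc(=O)oc2cccc(C)c12 | target

## Step count and weak points

Total steps: 13. Longest linear sequence: 11 (steps 1–5, 7–11, 13).

**Step 10 (proposed new method).** The rhodium cyclobutanolate may fail to cleave the bond to the sp2 carbon. Alternatively, the alkenyl-rhodium may be protonated before it reaches the enone, which would open the ring without closing the larger one.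

The fallback sets out from 11 and enlarges the ring by two known one-carbon steps:
- Dimethylsulfonium methylide adds 1,2 to the ketone and gives the spiro-epoxide ethyl (E)-5-[(1S)-2,2-dimethyl-4-methylidene-3-spiro-oxiranylcyclobutyl]-3-methylpent-2-enoate F1.
- LiI in THF opens the epoxide at CH2, and a strain-driven semipinacol shift of the alkenyl ring carbon gives the cyclopentanone ethyl (E)-5-[(1R)-2,2-dimethyl-5-methylidene-3-oxocyclopentyl]-3-methylpent-2-enoate F2. It is handled cold and without base, so that the β,γ-alkene does not move into conjugation.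
- TMSCHN2 with BF3·OEt2 at −78 °C then inserts one carbon. The less substituted α-CH2 migrates rather than CMe2, giving the α-silyl cyclohexanone ethyl (E)-5-[(1R)-2,2-dimethyl-6-methylidene-3-oxo-4-(trimethylsilyl)cyclohexyl]-3-methylpent-2-enoate F3.
- Dilute aqueous acid in THF removes the silyl group, and the route is rejoined at 13.

**Step 8 (together with the handling of 11 in step 9).** The unhindered α-methylidene cyclobutanone may oligomerise, take up the amine again, or undergo conjugate addition of the vinyl reagent.

The fallback sets out from 10 and never liberates the enone: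
- LiHMDS and then Eschenmoser's salt give the Mannich base ethyl (E)-5-[(1R)-4-[(dimethylamino)methyl]-2,2-dimethyl-3-oxocyclobutyl]-3-methylpent-2-enoate F4.
- Vinylcerium addition gives the amino alcohol ethyl (E)-5-[(1R)-4-[(dimethylamino)methyl]-3-ethenyl-3-hydroxy-2,2-dimethylcyclobutyl]-3-methylpent-2-enoate F5.
- H2O2 in MeOH oxidises only the amine, to the N-oxide of F5, F6.
- Warming in DMSO brings about a Cope elimination. This is syn and base-free, so no alkoxide-driven fragmentation can occur. It installs the exocyclic methylene, and the route is rejoined at 12.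

**Step 13.** The ambident coumarin anion may be alkylated at C-3 or at the lactone carbonyl oxygen, or the allylic phosphonium ion may be attacked with allylic transposition.

The fallback sets out from 16 and reverses the polarity. POCl3 converts 16 into 4-chloro-5-methylcoumarin F7. The primary alkoxide of 14 (NaH, 1 equiv, THF, 0 °C) then displaces chloride by addition–elimination at C-4, which can only give the 4-O-ether, and the route is rejoined at 17.

## Further compounds

F1 | step 10 | ethyl (E)-5-[(1S)-2,2-dimethyl-4-methylidene-3-spiro-oxiranylcyclobutyl]-3-methylpent-2-enoate | CCOC(=O)/C=C(\C)CC[C@@H]1C(=C)C2(CO2)C1(C)C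
F2 | step 10 | ethyl (E)-5-[(1R)-2,2-dimethyl-5-methylidene-3-oxocyclopentyl]-3-methylpent-2-enoate | C=C1CC(=O)C(C)(C)[C@@H]1CC/C(C)=C/C(=O)OCC
F3 | step 10 | ethyl (E)-5-[(1R)-2,2-dimethyl-6-methylidene-3-oxo-4-(trimethylsilyl)cyclohexyl]-3-methylpent-2-enoate | C=C1CC([Si](C)(C)C)C(=O)C(C)(C)[C@@H]1CC/C(C)=C/C(=O)OCC
F4 | step 8 | ethyl (E)-5-[(1R)-4-[(dimethylamino)methyl]-2,2-dimethyl-3-oxocyclobutyl]-3-methylpent-2-enoate | CCOC(=O)/C=C(\C)CC[C@@H]1C(CN(C)C)C(=O)C1(C)C
F5 | step 8 | ethyl (E)-5-[(1R)-4-[(dimethylamino)methyl]-3-ethenyl-3-hydroxy-2,2-dimethylcyclobutyl]-3-methylpent-2-enoate | CCOC(=O)/C=C(\C)CC[C@@H]1C(CN(C)C)C(O)(C=C)C1(C)C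
F6 | step 8 | N-oxide of F5 | CCOC(=O)/C=C(\C)CC[C@@H]1C(C[N+](C)(C)[O-])C(O)(C=C)C1(C)C
F7 | step 13 | 4-chloro-5-methylcoumarin | Cc1cccc2oc(=O)cc(Cl)c12
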